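The rate constants are assumed.

The watch on this repeat goes on substrate and product rather than on the catalyst forms, since free catalyst is charged at 1 mol% of the substrate.

    substrate + free catalyst ⇌ catalyst intermediate A (K1 = 120 M⁻¹, k1 = 892 M⁻¹ s⁻¹)
    coupling partner + catalyst intermediate A → catalyst intermediate B (k2 = 687 M⁻¹ s⁻¹)
    catalyst intermediate B → catalyst intermediate C (k3 = 6.32 s⁻¹)
    catalyst intermediate C ⇌ free catalyst + product (K4 = 0.0123 M, k4 = 23.7 s⁻¹)

| setting | birch | alder |
|---|---|---|
| substrate | 21 mM | 21 mM |
| coupling partner | 1.80 equiv | 1.80 equiv |
| free catalyst | 1 mol% | 1 mol% |
| time | 30 s | 12 s |

- which of these there is most of at the end, counted by the substrate in it, birch (catalyst intermediate B / product / catalyst intermediate C / substrate)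
- which of these there is most of at the end, counted by the substrate in it, alder (catalyst intermediate B / product / catalyst intermediate C / substrate)
- how much there is at the end of the one of these that leads, in percent of the substrate charged: birch
- how much there is at the end of the one of these that leads, in percent of the substrate charged: alder

Birch and alder carry the same charges and differ in their reading time, so they are two points on one curve. Release of product from catalyst intermediate C has a forward half-life of 0.029 s, shorter than the 0.11 s of catalyst intermediate B and far shorter than the 12 s of alder. My reckoning therefore takes that release as balanced: catalyst intermediate C stands to free catalyst as the product fraction to 0.586. This is product inhibition, and by this balance catalyst intermediate C gains on free catalyst as conversion grows.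

The turn time is the time one catalyst needs for one pass at a given conversion. It sums the waits in catalyst intermediates B and C, the wait for the coupling partner, and the wait for substrate capture. That last wait is lengthened by fall-back from catalyst intermediate A and by the balance above. The turn time comes to 0.308 s at the start, 0.417 s at 33.3 % conversion and 0.760 s at 66.7 %.

Conversion advances each second by the catalyst loading divided by the turn time. Over the early stretch the average of the first two values serves, the mean turn time 0.363 s. Conversion of 33.3 % then takes 12.1 s, and 66.7 % takes 31.7 s. Alder, read at 12 s, stands close to the earlier mark, so substrate should lead with about 66.7 %. Birch, read at 30 s, stands just short of the later mark, so product should lead with about 64.4 %.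

The forecast names product at 65 % for birch and substrate at 66 % for alder, noting that “product pulls free catalyst back into intermediate C”. Its figures lie close to those of the reckoning above, 64.4 % for birch and 66.7 % for alder.

The simulation gives product at 66.1 % in birch and substrate at 65.9 % in alder. The lead therefore changes hands between the two readings, and birch still holds 59.1 % substrate at 15.0 s, so the crossing comes later than that reading. A neighbouring flask, birch with 0.25 mol% of free catalyst, runs the same 30 s. Its loading times its time, divided by the mean turn time 0.363 s, gives 20.7 % conversion, which lies inside the early stretch. That flask reads 22.2 % product, and substrate leads there with 78 %.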